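(The data stem from a simulated flask with made-up constants; scatter was added.)

Slowness shows first: after 10.0 h the autumn electrophile still falls from 49.2% to 27.2%, while its product creeps from 35.5% to 42.9%.

| flask | electrophile | nucleophile | protic impurity | remark | time |
|---|---|---|---|---|---|
| autumn | 0.14 M | 0.14 M | 0.070 M | run made earlier |  |
| spring | 0.14 M | 0.22 M | 0.070 M | run made earlier |  |
| eta | 0.14 M | 0.110 M | 0.0700 M |  | 30 h |
| theta | 0.14 M | 0.170 M | 0.0700 M |  | 30 h |

- autumn (time / h: electrophile / %, product / %): 2.00: 78.5, 19.9; 6.00: 57.9, 33.6; 10.0: 49.2, 35.5; 15.0: 39.4, 37.6; 25.0: 29.7, 43.3; 30.0: 27.2, 42.9
- spring (time / h: electrophile / %, product / %): 2.50: 65.2, 32.5; 4.00: 50.8, 40.2; 6.00: 45.5, 46.4; 10.0: 35.4, 52.0; 20.0: 20.0, 61.7; 30.0: 13.5, 62.1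

(each reading ± 1 percentage point)

- the numbers in the tables scatter with a standard deviation of 1 percentage point
- steps under discussion: electrophile + nucleophile -> acid set free + product; nucleophile + acid set free <-> protonated nucleophile; nucleophile + protic impurity -> quenched reagent; electrophile <-> dormant form
- what has gone from electrophile into another species counts as reacted, even if it can come back

1. part of the electrophile that has reacted at the end, eta
2. part of the electrophile that has reacted at the end, theta
3. what raising the concentration of nucleophile from its lowest to its highest value here does to the part of the electrophile that has reacted (changes below 5 percentage points count as none) (no change / it falls / it rises)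

Two chemists argue over eta and theta. The clock reader takes the electrophile lost but not found as product, the drain: at 6.00 h that is 8.50% in autumn and 8.10% in spring, equal within the scatter, so at that time the drain does not differ between the two charges of nucleophile. She expects the reacted part to follow the time. Eta is charged below autumn and theta above it, so she puts both near autumn's 72.8%, with no change between them.

The budget reader treats nucleophile as the limiting reagent. Autumn and spring have the same c(electrophile) and c(protic impurity), yet at 30.0 h spring has reacted 86.5% against autumn's 72.8%. He reckons with the leverage, the extra c(electrophile) reacted by that time per extra c(nucleophile) charged: 0.240, a reading with its scatter. Across the span from eta to theta it gives 10 percentage points, more than the margin of 5 points. Anchored on autumn, it gives 67.7% for eta and 77.9% for theta.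

The forecast takes the budget side by another route, a plateau of product for each flask and then the drain on the rest, since “Dormancy continues regardless”. For eta it says 69%, higher than his reckoning, for theta 78%, and for the trend: it rises.

    electrophile + nucleophile → acid set free + product (k = 1.10 /M/h)
    nucleophile + acid set free ⇌ protonated nucleophile, settled at all times (K = 180 /M)
    nucleophile + protic impurity → quenched reagent (k = 1.60 /M/h)
    electrophile ⇌ dormant form (K = 11.0, k = 0.0240 /h)

The flasks give 69.9% for eta and 78.8% for theta, and between them it rises by 8.9 points. The clock reader keeps a region: around theta, with the other charges and the time held, c(nucleophile) between 0.135 M and 0.207 M moves the reacted part by less than 5 points. The leverage between eta and theta comes to 0.208, against the 0.240 read earlier. Carried down from theta to a neighbour charged with 0.043 M of nucleophile, 0.240 gives 57.0%, and that neighbour stands at 58.6%.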